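## Retrosynthetic overview

1. The target is reached by debenzylation and LiAlH4 reduction of the all-trans 1-aryl-tetralin-2,3-diester. C2 and C3 are α to esters and are set thermodynamically (NaOMe) relative to C1, so C1 is the only centre that needs asymmetric control.
2. That diester comes from conjugate reduction of a (1R)-1-aryl-1,2-dihydronaphthalene-2,3-diester.
3. Key step: the C1–C8a bond and the C1 stereocentre are made together by an enantioselective Pd-catalysed reductive (6-endo) cyclisation of an (E,E)-2-arylidene-3-(2-bromoarylidene)succinate. This is the only ring formed in the route; both arenes arrive preformed.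
4. The diene comes from a Stobbe union of an arylidene succinate (Heck coupling of an aryl bromide with dimethyl itaconate) with a 2-bromobenzaldehyde.
5. Both aryl halves come from catechol by reversing the order of O-methylation and O-benzylation, so that Br ends up para to OBn (pendant ring) or para to OMe (fused ring).

Assumption: the SMILES is read as the all-trans (1R,2S,3S)-aryltetralin, i.e. (6S,7S,8R), the enantiomer of (+)-isolariciresinol. Tetralin numbering is used throughout (C1 = ArCH, C2/C3 = CH–CH2OH, C4 = CH2, C4a/C8a = ring-fusion carbons). The (R)-ligand in step 11 is assumed to give (1R); if it gives the opposite sense, the (S)-ligand is used.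

## Route

**Step 1**
Reactants: 1 catechol
Product: 2 2-methoxyphenol (guaiacol)
Conditions: MeI (0.9 equiv), K2CO3, acetone, reflux (excess catechol recovered)
Reagents that add atoms: iodomethane, CI
Why: Williamson mono-O-methylation; catechol in excess limits dimethylation.

**Step 2**
Reactants: 2 2-methoxyphenol
Product: 3 4-bromo-2-methoxyphenol
Conditions: NBS, MeCN, 0 °C
Reagents that add atoms: N-bromosuccinimide, O=C1CCC(=O)N1Br
Why: Electrophilic aromatic bromination goes para to the free OH, the strongest director.

**Step 3**
Reactants: 3 4-bromo-2-methoxyphenol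
Product: 4 1-(benzyloxy)-4-bromo-2-methoxybenzene
Conditions: BnBr, K2CO3, DMF, 60 °C
Reagents that add atoms: benzyl bromide, BrCc1ccccc1
Why: Williamson ether synthesis; benzyl survives every later step until the final hydrogenolysis.

**Step 4**
Reactants: 5 itaconic anhydride
Product: 6 dimethyl itaconate (dimethyl 2-methylidenebutanedioate)
Conditions: MeOH, cat. H2SO4, reflux
Reagents that add atoms: methanol, CO (two equivalents incorporated)
Why: Anhydride methanolysis followed by Fischer esterification.

**Step 5**
Reactants: 4 1-(benzyloxy)-4-bromo-2-methoxybenzene; 6 dimethyl itaconate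
Product: 7 dimethyl (2E)-2-{[4-(benzyloxy)-3-methoxyphenyl]methylidene}butanedioate
Conditions: Pd(OAc)2 (3 mol %), P(o-tol)3 (6 mol %), NaOAc, n-Bu4NBr, DMF, 100 °C
Reagents that add atoms: none
Why: Mizoroki–Heck coupling; aryl adds to the CH2 terminus and β-H elimination toward the benzylic hydrogens gives the conjugated E-arylidene (aryl trans to the ester). This forms the C1–aryl bond.

**Step 6**
Reactants: 1 catechol
Product: 8 2-(benzyloxy)phenol
Conditions: BnBr (0.9 equiv), K2CO3, acetone, reflux
Reagents that add atoms: benzyl bromide, BrCc1ccccc1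
Why: Williamson mono-O-benzylation with catechol in excess.

**Step 7**
Reactants: 8 2-(benzyloxy)phenol
Product: 9 2-(benzyloxy)-4-bromophenol
Conditions: NBS, MeCN, 0 °C
Reagents that add atoms: N-bromosuccinimide, O=C1CCC(=O)N1Br
Why: Bromination para to the free OH, which places Br para to the oxygen that becomes OMe (the future C8a).

**Step 8**
Reactants: 9 2-(benzyloxy)-4-bromophenol
Product: 10 2-(benzyloxy)-4-bromo-1-methoxybenzene
Conditions: MeI, K2CO3, DMF, rt
Reagents that add atoms: iodomethane, CI
Why: Williamson O-methylation.

**Step 9**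
Reactants: 10 2-(benzyloxy)-4-bromo-1-methoxybenzene
Product: 11 4-(benzyloxy)-2-bromo-5-methoxybenzaldehyde
Conditions: Cl2CHOMe, TiCl4, CH2Cl2, –78 → –20 °C; then ice/H2O
Reagents that add atoms: dichloromethyl methyl ether, COC(Cl)Cl (formyl carbon); water, O (formyl oxygen on hydrolysis)
Why: Rieche formylation; the position para to OBn and ortho to Br is favoured by both directors, as in other electrophilic substitutions of 4-bromo-1,2-dialkoxybenzenes.

**Step 10**
Reactants: 7 arylidene succinate; 11 bromo-aldehyde
Product: 12 dimethyl (2E,3E)-2-{[4-(benzyloxy)-3-methoxyphenyl]methylidene}-3-{[4-(benzyloxy)-2-bromo-5-methoxyphenyl]methylidene}butanedioate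
Conditions: KOt-Bu, t-BuOH/THF, 0 → 50 °C; then MeI, DMF, rt (one pot); E,E isomer purified by crystallisation
Reagents that add atoms: iodomethane, CI (methyl of the ester re-formed from the Stobbe carboxylate)
Why: Stobbe condensation (aldol, lactonisation, E1cB opening) gives the second E-arylidene, and the liberated carboxylate is methylated in situ. This forms the C3–C4 bond.

**Step 11**
Reactants: 12 (E,E)-bis(arylidene)succinate
Product: 13 dimethyl (1R)-7-(benzyloxy)-1-[4-(benzyloxy)-3-methoxyphenyl]-6-methoxy-1,2-dihydronaphthalene-2,3-dicarboxylate (C2 configuration not controlled; reset in step 12)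
Conditions: Pd2(dba)3 (2.5 mol %), (R)-DTBM-SEGPHOS (6 mol %), HCO2Na (1.5 equiv), DMF/H2O 20:1, 80 °C
Reagents that add atoms: none
Why: Proposed new method: an enantioselective intramolecular reductive Heck (cyclisation–hydride capture) in the 6-endo mode. Oxidative addition into the C8a–Br bond is followed by insertion of the twisted 1,3-diene at its remote terminus C1; this is favoured over 5-exo attack at C2 because it gives a cyclic η3-allyl/oxa-allyl Pd over C2–C3–C4, whereas 5-exo would give a quaternary carbon and an unstabilised alkyl-Pd. Formate then delivers hydride. The chiral bisphosphine selects one helical s-cis conformer of the achiral diene and so sets C1 as R. Any 1,4-dihydro regioisomer or C2 epimer converges in step 12. The closest known reaction types are Pd-catalysed enantioselective intramolecular reductive Heck cyclisations (e.g. endo closure to 3-arylindanones) and aryl-Pd insertion into 1,3-dienes to give π-allyl-Pd; the same ring closure of dibenzylidenesuccinates is known only in racemic form under acid or light.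

**Step 12**
Reactants: 13 (1R)-dihydronaphthalene diester
Product: 14 dimethyl (1R,2S,3S)-7-(benzyloxy)-1-[4-(benzyloxy)-3-methoxyphenyl]-6-methoxy-1,2,3,4-tetrahydronaphthalene-2,3-dicarboxylate (all-trans)
Conditions: Cu(OAc)2·H2O (5 mol %), 1,2-bis(diphenylphosphino)benzene (5 mol %), PMHS, t-BuOH, toluene, rt; then NaOMe, MeOH, 60 °C
Reagents that add atoms: none
Why: CuH conjugate reduction saturates the C3=C4 enoate under neutral conditions, without alkene migration toward C1. Methoxide then epimerises C2 and C3 (both α to esters) to the all-equatorial trans,trans diester; C1 is not acidic and stays R, so C2 and C3 are set as S,S.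

**Step 13**
Reactants: 14 all-trans diester
Product: 15 [(1R,2S,3S)-7-(benzyloxy)-1-[4-(benzyloxy)-3-methoxyphenyl]-6-methoxy-1,2,3,4-tetrahydronaphthalene-2,3-diyl]dimethanol
Conditions: LiAlH4, THF, 0 °C → rt
Reagents that add atoms: none
Why: Ester reduction to the diol; C2 and C3 are no longer epimerisable afterwards.

**Step 14**
Reactants: 15 dibenzyl diol
Product: 16 target, (1R,2S,3S)-7-hydroxy-1-(4-hydroxy-3-methoxyphenyl)-6-methoxy-1,2,3,4-tetrahydronaphthalene-2,3-dimethanol
Conditions: H2 (1 atm), 10% Pd/C, EtOAc/MeOH, rt
Reagents that add atoms: none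
Why: Hydrogenolysis of the two aryl benzyl ethers; no stereocentre or C–C bond is affected.

## Compound list

1 | catechol | Oc1ccccc1O | starting material
2 | 2-methoxyphenol | COc1ccccc1O | intermediate
3 | 4-bromo-2-methoxyphenol | COc1cc(Br)ccc1O | intermediate
4 | 1-(benzyloxy)-4-bromo-2-methoxybenzene | COc1cc(Br)ccc1OCc1ccccc1 | intermediate
5 | itaconic anhydride | C=C1CC(=O)OC1=O | starting material
6 | dimethyl itaconate | COC(=O)CC(=C)C(=O)OC | intermediate
7 | dimethyl (2E)-2-{[4-(benzyloxy)-3-methoxyphenyl]methylidene}butanedioate | COC(=O)C/C(=C\c1ccc(OCc2ccccc2)c(OC)c1)C(=O)OC | intermediate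
8 | 2-(benzyloxy)phenol | Oc1ccccc1OCc1ccccc1 | intermediate
9 | 2-(benzyloxy)-4-bromophenol | Oc1ccc(Br)cc1OCc1ccccc1 | intermediate
10 | 2-(benzyloxy)-4-bromo-1-methoxybenzene | COc1ccc(Br)cc1OCc1ccccc1 | intermediate
11 | 4-(benzyloxy)-2-bromo-5-methoxybenzaldehyde | O=Cc1cc(OC)c(OCc2ccccc2)cc1Br | intermediate
12 | dimethyl (2E,3E)-2-{[4-(benzyloxy)-3-methoxyphenyl]methylidene}-3-{[4-(benzyloxy)-2-bromo-5-methoxyphenyl]methylidene}butanedioate | COC(=O)/C(=C/c1ccc(OCc2ccccc2)c(OC)c1)/C(=C\c1cc(OC)c(OCc2ccccc2)cc1Br)C(=O)OC | intermediate
13 | dimethyl (1R)-7-(benzyloxy)-1-[4-(benzyloxy)-3-methoxyphenyl]-6-methoxy-1,2-dihydronaphthalene-2,3-dicarboxylate (C2 unassigned) | COc1cc([C@@H]2c3cc(OCc4ccccc4)c(OC)cc3C=C(C(=O)OC)C2C(=O)OC)ccc1OCc1ccccc1 | intermediate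
14 | dimethyl (1R,2S,3S)-7-(benzyloxy)-1-[4-(benzyloxy)-3-methoxyphenyl]-6-methoxy-1,2,3,4-tetrahydronaphthalene-2,3-dicarboxylate | COc1cc([C@@H]2c3cc(OCc4ccccc4)c(OC)cc3C[C@H](C(=O)OC)[C@H]2C(=O)OC)ccc1OCc1ccccc1 | intermediate
15 | [(1R,2S,3S)-7-(benzyloxy)-1-[4-(benzyloxy)-3-methoxyphenyl]-6-methoxy-1,2,3,4-tetrahydronaphthalene-2,3-diyl]dimethanol | COc1cc([C@@H]2c3cc(OCc4ccccc4)c(OC)cc3C[C@H](CO)[C@H]2CO)ccc1OCc1ccccc1 | intermediate
16 | (1R,2S,3S)-7-hydroxy-1-(4-hydroxy-3-methoxyphenyl)-6-methoxy-1,2,3,4-tetrahydronaphthalene-2,3-dimethanol | COc1cc([C@@H]2c3cc(O)c(OC)cc3C[C@H](CO)[C@H]2CO)ccc1O | target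

## Step count and risks

Total steps: 14.
Longest linear sequence: 9 steps (1 → 2 → 3 → 4 → 7 → 12 → 13 → 14 → 15 → 16, i.e. steps 1, 2, 3, 5, 10–14; the branch through steps 6–9 is equally long). 9/14 = 0.64.

Three steps most likely to fail:

1. **Step 11 (proposed new Pd-catalysed asymmetric 6-endo reductive cyclisation).** Risks are 5-exo closure, simple hydrodebromination, Heck aromatisation to the arylnaphthalene, and low or reversed ee. Fallback with known chemistry: abandon the bromide and the Pd closure.
   - Stobbe condensation of 4-(benzyloxy)-3-methoxybenzaldehyde (from 4 by Br/Li exchange and DMF) with dimethyl succinate (from succinic anhydride and MeOH).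
   - Rh–bisphosphine asymmetric hydrogenation of the half-ester, then reduction and lactonisation to (S)-β-(4-benzyloxy-3-methoxybenzyl)-γ-butyrolactone.
   - LDA aldol with the same aldehyde, then TFA Friedel–Crafts cyclisation to the all-trans aryltetralin lactone.
   - LiAlH4 reduction and hydrogenolysis.

2. **Step 9 (Rieche formylation of a bromo-aryl benzyl ether).** Risks are Lewis-acid debenzylation and incomplete regiocontrol. Fallback: install the groups in the opposite order. Formylate 4 (n-BuLi, DMF) to 4-(benzyloxy)-3-methoxybenzaldehyde, then brominate (Br2, NaOAc, AcOH); bromine enters para to OMe and ortho to CHO to give the same 11.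

3. **Step 10 (Stobbe union).** Risks are E/Z mixtures and base-induced scrambling of the existing arylidene, and geometric purity matters for step 11. Fallback: assemble the diene in the reverse order by the classical double Stobbe sequence. Condense 11 with dimethyl succinate, re-esterify, then condense that arylidene succinate with 4-(benzyloxy)-3-methoxybenzaldehyde and methylate, so the pendant-ring arylidene is introduced last.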